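8.50% of the alder charge was still missing from the product at 3.00 min, and I had to carry that gap forward to 4.0 min.

all flasks: gas 0.15 mM (held)

| run | substrate | remark | time |
|---|---|---|---|
| alder | 5.6 × 10⁻⁴ M | run made earlier |  |
| cedar | 0.0032 M | run made earlier |  |
| Sunday's | 4.0 × 10⁻⁴ M |  | 4.0 min |
| Monday's | 6.0 × 10⁻⁴ M |  | 4.0 min |
| Thursday's | 0.0010 M |  | 4.0 min |
| Tuesday's | 0.0015 M |  | 4.0 min |
| Friday's | 0.0025 M |  | 4.0 min |

| run | time / min | product / % | substrate / % |
|---|---|---|---|
| alder | 0.417 | 19.3 | 10.4 |
| alder | 0.833 | 42.4 | 0.6 |
| alder | 1.33 | 62.9 | 0.1 |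
| alder | 1.50 | 67.8 | 0.2 |
| alder | 2.00 | 78.8 | 0.2 |
| alder | 2.50 | 87.1 | 0.4 |
| alder | 3.00 | 91.5 | 0 |
| cedar | 0.250 | 8.7 | 25.7 |
| cedar | 0.333 | 13.3 | 15.7 |
| cedar | 0.500 | 22.5 | 6.8 |
| cedar | 0.833 | 40.5 | 1.2 |
| cedar | 1.33 | 60.1 | 0.2 |
| cedar | 2.00 | 76.9 | 0.9 |
| cedar | 3.00 | 90.2 | 0.5 |

(each reading ± 0.3 percentage points)

- the analysis behind the earlier runs scatters by 0.3 percentage points, standard deviation
- at the start none of the gas is in solution
- "hardly changes" means that all values lie within two and a half points (for a concentration: within two and a half percent of the largest)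

- amount of product at the end, in percent of the substrate charged for Sunday's, Monday's, Thursday's, Tuesday's, Friday's, in this order
- how that number moves from the first to the last of them (rises all the way / rises, then falls / falls all the way / falls, then rises / hardly changes)

My bench rule was that a tail closes by the same share each minute, so I took two late readings per run. In alder the gap fell from 21.2% at 2.00 min to 8.50%, which gave a tail rate of 0.914 min⁻¹, the logarithm of the fall in the gap per unit of time. I put the gap back through the same step once more and reached 3.41% at 4.0 min, so 96.6% product. Cedar's readings, with their scatter, gave a tail rate of 0.857 min⁻¹, lower than alder's, and so a gap of 4.16%.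

The border I set on the rule was the span of charges it had been seen in. That span was a charge ratio of 5.71, with cedar's c(substrate) already 21.3 times the held c(gas). Friday's charge lay inside that span, but Sunday's was 0.714 of alder's, just outside it. My reckoned gaps for alder and cedar differed by 0.75 percentage points, so I expected the row to fall by about that or less, which counts as hardly changing.

The forecast gave 96.3%, 96.3%, 96.2%, 96% and 95.8%, shape "hardly changes", noting that “the percent curves nearly coincide”. Its first value was lower than mine.

The flasks gave 96.4%, 96.4%, 96.4%, 96.3% and 96.1%, shape "hardly changes".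

    partner + intermediate → product (k = 98.0 L mol⁻¹ s⁻¹)
    gas ⇌ partner, rate k2*(csat - [partner]) (kL = 2.10 s⁻¹)
    substrate → intermediate (k = 0.0920 s⁻¹)

In Sunday's flask at 0.594 min, the half-life of the substrate was 0.13 min and that of the intermediate, by its pseudo-first-order step with the partner, was 0.80 min, which is 6.34 times longer. Alder's tail rate, read as a half-life, gives 0.758 min, beside that 0.80 min. Friday's flask held 22.1% intermediate at 2.00 min, which alder's tail rate carries to 3.55% at 4.00 min, and Friday's flask held 3.87%.

(Readings and results come from a simulation for substances that don't exist; the scatter is artificial.)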